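**Retrosynthetic overview**
1. Feature: in ring A (C1 CO2Me, C2 CH2O-acyl, C3 H, C4 OH, C5 CH3, C6 OH) the ester carbon C1 and the acyloxymethyl carbon C2 are neighbours, like the two sp carbons of a 4-acyloxybut-2-ynoate. C3–C6 is a four-carbon unit oxygenated at C4 and C6 with the methyl on C5, the pattern of methyl 2-methylacetoacetate.
2. Last disconnection: the two MOM ethers on the ring B hydroxyls, removed in acidic methanol.
3. Key disconnection: bonds C2–C3 and C1–C6 of ring A, by Diels–Alder reaction of a 1-methoxy-2-methyl-1,3-bis(trimethylsilyloxy)diene with the ynoate that already carries ring B as its ester, followed by aromatisation. The benzylic oxygen is acylated before ring A exists, so no phthalide can form.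
4. Ynoate: carboxylate O-alkylation of MOM-protected haematommic acid with methyl 4-bromobut-2-ynoate. The acid comes from orcinol by MOM protection, directed lithiation–formylation, bromination and bromine–lithium exchange–carboxylation with the aldehyde masked in the flask.
5. Ring order: ring B is bought as orcinol and only functionalised; ring A is the only ring formed, in the key step.

Key step: step 9

Remark: the target has no stereocentre. The geometry of the ketene acetal double bond of the diene (drawn 1Z) and of the enol ether before it is not controlled and does not matter, because these carbons end up in the aromatic ring.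
Remark: methyl 4-bromobut-2-ynoate is made from the commercial alcohol rather than bought. Ring A is numbered as in line 1; ring B is numbered as a benzoic acid (C1' carboxyl, C2' and C4' oxygens, C3' formyl, C6' methyl).

**Route**

Step 1
Reactants: 1 orcinol (5-methylbenzene-1,3-diol)
Product: 2 1,3-bis(methoxymethoxy)-5-methylbenzene
Conditions: NaH, MOMCl, DMF, 0 °C → rt
Reagents that add atoms: chloromethyl methyl ether, COCCl
Why: Double Williamson-type O-alkylation of the sodium phenoxides by the highly reactive α-chloro ether should give the bis(MOM) ether, whose acetal oxygens later direct the lithiation.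

Step 2
Reactants: 2 1,3-bis(methoxymethoxy)-5-methylbenzene
Product: 5 2,6-bis(methoxymethoxy)-4-methylbenzaldehyde, via aryllithium 3 (not isolated), via lithium hemiaminal alkoxide 4 (not isolated)
Conditions: n-BuLi, TMEDA, THF, 0 °C; DMF, 0 °C → rt; H2O
Reagents that add atoms: N,N-dimethylformamide, CN(C)C=O
Why: Directed ortho-metalation should occur at the one hydrogen flanked and coordinated by both MOM ethers, and the aryllithium is formylated by DMF (Bouveault aldehyde synthesis), the aldehyde being released from the hemiaminal alkoxide on quenching with water.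

Step 3
Reactants: 5 2,6-bis(methoxymethoxy)-4-methylbenzaldehyde
Product: 6 3-bromo-2,6-bis(methoxymethoxy)-4-methylbenzaldehyde
Conditions: NBS (1.0 equiv), DMF, 0 °C → rt, dark
Reagents that add atoms: N-bromosuccinimide, O=C1CCC(=O)N1Br
Why: Electrophilic aromatic bromination should go to C3 (equivalent to C5 by symmetry), which is ortho to one acetal oxygen, para to the other, ortho to the methyl and meta to the formyl group, and one equivalent of NBS without acid leaves the MOM ethers and the benzylic methyl alone.

Step 4
Reactants: 6 3-bromo-2,6-bis(methoxymethoxy)-4-methylbenzaldehyde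
Product: 10 3-formyl-2,4-bis(methoxymethoxy)-6-methylbenzoic acid, via lithium morpholino alkoxide 7 (not isolated), via lithiated morpholino alkoxide 8 (not isolated), via dilithium carboxylate 9 (not isolated)
Conditions: morpholine, n-BuLi, THF, −78 → −40 °C; n-BuLi, −78 °C; CO2, −78 → 0 °C; 1 M HCl to pH 3, 0 °C
Reagents that add atoms: carbon dioxide, O=C=O
Why: Lithium morpholide adds to the aldehyde and masks it in the flask as an α-amino alkoxide that n-BuLi does not attack, bromine–lithium exchange then gives the aryllithium that CO2 carboxylates, and brief cold acidification collapses the hemiaminal and frees the acid without cleaving the MOM acetals (in situ aldehyde protection, halogen–metal exchange, carboxylation).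

Step 5
Reactants: 11 methyl 4-hydroxybut-2-ynoate
Product: 12 methyl 4-bromobut-2-ynoate
Conditions: PBr3, pyridine (cat.), Et2O, −10 °C → rt
Reagents that add atoms: phosphorus tribromide, BrP(Br)Br
Why: PBr3 converts the primary propargylic alcohol into its bromophosphite, which bromide displaces in an SN2 reaction, and the cold, base-poor conditions should not touch the conjugated ynoate.

Step 6
Reactants: 10 3-formyl-2,4-bis(methoxymethoxy)-6-methylbenzoic acid; 12 methyl 4-bromobut-2-ynoate
Product: 14 4-methoxy-4-oxobut-2-yn-1-yl 3-formyl-2,4-bis(methoxymethoxy)-6-methylbenzoate, via potassium carboxylate 13 (not isolated)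
Conditions: KHCO3, DMF, rt; then 12, 0 °C → rt
Reagents that add atoms: none
Why: SN2 O-alkylation of the carboxylate by the primary propargylic bromide makes the ester bond at the unhindered CH2 and not at the di-ortho-substituted acyl carbon, and KHCO3 is basic enough for the acid but too weak to isomerise the bromo ynoate or disturb the aldehyde and MOM ethers.

Step 7
Reactants: 15 methyl 2-methyl-3-oxobutanoate (methyl 2-methylacetoacetate)
Product: 16 methyl 2-methyl-3-(trimethylsilyloxy)but-2-enoate
Conditions: TMSCl, Et3N, hexane, rt
Reagents that add atoms: chlorotrimethylsilane, C[Si](C)(C)Cl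
Why: Soft enolisation of the β-keto ester by Et3N and O-silylation with TMSCl should give the conjugated silyl enol ether (silyl enol ether formation), isolated by filtration and distillation without contact with water.

Step 8
Reactants: 16 methyl 2-methyl-3-(trimethylsilyloxy)but-2-enoate
Product: 18 (1Z)-1-methoxy-2-methyl-1,3-bis(trimethylsilyloxy)buta-1,3-diene, via lithium dienolate 17 (not isolated)
Conditions: LiN(i-Pr)2, THF, −78 °C; TMSCl, −78 → 0 °C; pentane, filtration
Reagents that add atoms: chlorotrimethylsilane, C[Si](C)(C)Cl
Why: LiN(i-Pr)2 removes a proton from the C4 methyl of the β-silyloxy enoate to give the extended ester dienolate, which TMSCl silylates on oxygen (silyl ketene acetal formation) to give the 1,3-bis(silyloxy) diene, used after a non-aqueous work-up.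

Step 9
Reactants: 14 4-methoxy-4-oxobut-2-yn-1-yl 3-formyl-2,4-bis(methoxymethoxy)-6-methylbenzoate; 18 (1Z)-1-methoxy-2-methyl-1,3-bis(trimethylsilyloxy)buta-1,3-diene
Product: 21 methyl 2-({[3-formyl-2,4-bis(methoxymethoxy)-6-methylbenzoyl]oxy}methyl)-4,6-dihydroxy-5-methylbenzoate, via cyclohexadiene cycloadduct 19 (not isolated), via bis(trimethylsilyl) ether 20 (not isolated)
Conditions: 18 (3 equiv), toluene, 110 °C, sealed tube; then 5% aq. citric acid, THF, 0 °C
Reagents that add atoms: none
Why: A thermal normal-electron-demand Diels–Alder reaction joins the CH2 terminus of 18 to the ynoate β-carbon (bond C2–C3) and the ketene acetal carbon to the α-carbon (bond C1–C6) in a concerted, asynchronous [4+2] process, the closest known reaction type being the cycloaddition of 1-alkoxy-1,3-bis(silyloxy)butadienes with acetylenic esters to give resorcylates. Ring A is closed intermolecularly as a six-membered carbocycle by this two-bond annulation, first as cyclohexa-1,4-diene 19, which loses methanol by 1,4-elimination across the C6 ketal carbon and the C3 methylene to give the aromatic bis(silyl) ether 20. No stereocentre is set, because the single sp3 centre of racemic 19 becomes aromatic, which also makes the ketene acetal geometry irrelevant. The step needs regioselectivity, and the matched polarisation should secure it: the largest HOMO coefficient of the diene lies on its unsubstituted CH2 carbon and the largest LUMO coefficient of the dienophile on the carbon β to the ester. It also needs chemoselectivity for the alkyne over the ring B aldehyde, which rests on the absence of any Lewis acid and on the shielding and deactivation of that aldehyde by its two ortho acetal oxygens. Cold dilute citric acid should then cleave only the two aryl O–SiMe3 bonds and leave the MOM ethers, both esters and the benzylic C–O bond intact.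

Step 10
Reactants: 21 methyl 2-({[3-formyl-2,4-bis(methoxymethoxy)-6-methylbenzoyl]oxy}methyl)-4,6-dihydroxy-5-methylbenzoate
Product: 22 methyl 2-{[(3-formyl-2,4-dihydroxy-6-methylbenzoyl)oxy]methyl}-4,6-dihydroxy-5-methylbenzoate (target)
Conditions: HCl (1.25 M in MeOH), CH2Cl2, 0 °C → rt
Reagents that add atoms: none
Why: Acid-catalysed methanolysis (acetal exchange) should remove the two MOM groups, each labile because it sits ortho to a carbonyl group, while methanol traps the methoxymethyl cation as dimethoxymethane so that it cannot alkylate electron-rich ring A, and the hindered benzylic ester and the methyl ester (degenerate exchange in methanol) survive.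

**Compound list**
1 | orcinol (5-methylbenzene-1,3-diol) | Cc1cc(O)cc(O)c1 | starting material
2 | 1,3-bis(methoxymethoxy)-5-methylbenzene | Cc1cc(OCOC)cc(OCOC)c1 | intermediate
3 | [2,6-bis(methoxymethoxy)-4-methylphenyl]lithium | [Li]c1c(OCOC)cc(C)cc1OCOC | intermediate (not isolated)
4 | lithium [2,6-bis(methoxymethoxy)-4-methylphenyl](dimethylamino)methanolate, racemic | CN(C)C(O[Li])c1c(OCOC)cc(C)cc1OCOC | intermediate (not isolated)
5 | 2,6-bis(methoxymethoxy)-4-methylbenzaldehyde | O=Cc1c(OCOC)cc(C)cc1OCOC | intermediate
6 | 3-bromo-2,6-bis(methoxymethoxy)-4-methylbenzaldehyde | O=Cc1c(OCOC)c(Br)c(C)cc1OCOC | intermediate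
7 | lithium [3-bromo-2,6-bis(methoxymethoxy)-4-methylphenyl](morpholin-4-yl)methanolate, racemic | [Li]OC(N1CCOCC1)c1c(OCOC)c(Br)c(C)cc1OCOC | intermediate (not isolated)
8 | lithium [3-lithio-2,6-bis(methoxymethoxy)-4-methylphenyl](morpholin-4-yl)methanolate, racemic | [Li]OC(N1CCOCC1)c1c(OCOC)c([Li])c(C)cc1OCOC | intermediate (not isolated)
9 | lithium 3-[(lithiooxy)(morpholin-4-yl)methyl]-2,4-bis(methoxymethoxy)-6-methylbenzoate, racemic | [Li]OC(N1CCOCC1)c1c(OCOC)c(C(=O)O[Li])c(C)cc1OCOC | intermediate (not isolated)
10 | 3-formyl-2,4-bis(methoxymethoxy)-6-methylbenzoic acid | O=Cc1c(OCOC)c(C(=O)O)c(C)cc1OCOC | intermediate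
11 | methyl 4-hydroxybut-2-ynoate | COC(=O)C#CCO | starting material
12 | methyl 4-bromobut-2-ynoate | COC(=O)C#CCBr | intermediate
13 | potassium 3-formyl-2,4-bis(methoxymethoxy)-6-methylbenzoate | [K+].[O-]C(=O)c1c(C)cc(OCOC)c(C=O)c1OCOC | intermediate (not isolated)
14 | 4-methoxy-4-oxobut-2-yn-1-yl 3-formyl-2,4-bis(methoxymethoxy)-6-methylbenzoate | COC(=O)C#CCOC(=O)c1c(C)cc(OCOC)c(C=O)c1OCOC | intermediate
15 | methyl 2-methyl-3-oxobutanoate, racemic | COC(=O)C(C)C(C)=O | starting material
16 | methyl 2-methyl-3-(trimethylsilyloxy)but-2-enoate, E/Z mixture, drawn without geometry | COC(=O)C(C)=C(C)O[Si](C)(C)C | intermediate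
17 | lithium (1E)-1-methoxy-2-methyl-3-(trimethylsilyloxy)buta-1,3-dien-1-olate | CO/C(O[Li])=C(\C)C(=C)O[Si](C)(C)C | intermediate (not isolated)
18 | (1Z)-1-methoxy-2-methyl-1,3-bis(trimethylsilyloxy)buta-1,3-diene | CO/C(O[Si](C)(C)C)=C(\C)C(=C)O[Si](C)(C)C | intermediate
19 | methyl 2-({[3-formyl-2,4-bis(methoxymethoxy)-6-methylbenzoyl]oxy}methyl)-6-methoxy-5-methyl-4,6-bis(trimethylsilyloxy)cyclohexa-1,4-diene-1-carboxylate, racemic | COC(=O)C1=C(COC(=O)c2c(C)cc(OCOC)c(C=O)c2OCOC)CC(O[Si](C)(C)C)=C(C)C1(OC)O[Si](C)(C)C | intermediate (not isolated)
20 | methyl 2-({[3-formyl-2,4-bis(methoxymethoxy)-6-methylbenzoyl]oxy}methyl)-5-methyl-4,6-bis(trimethylsilyloxy)benzoate | COC(=O)c1c(COC(=O)c2c(C)cc(OCOC)c(C=O)c2OCOC)cc(O[Si](C)(C)C)c(C)c1O[Si](C)(C)C | intermediate (not isolated)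
21 | methyl 2-({[3-formyl-2,4-bis(methoxymethoxy)-6-methylbenzoyl]oxy}methyl)-4,6-dihydroxy-5-methylbenzoate | COC(=O)c1c(COC(=O)c2c(C)cc(OCOC)c(C=O)c2OCOC)cc(O)c(C)c1O | intermediate
22 | methyl 2-{[(3-formyl-2,4-dihydroxy-6-methylbenzoyl)oxy]methyl}-4,6-dihydroxy-5-methylbenzoate | COC(=O)c1c(COC(=O)c2c(C)cc(O)c(C=O)c2O)cc(O)c(C)c1O | target

**Step count**
Total: 10 steps. Longest linear sequence: 7 steps (steps 1, 2, 3, 4, 6, 9, 10); steps 5, 7 and 8 are side branches.

**Steps most likely to fail, with fallbacks**

Step 9. The cycloaddition to an internal ynoate may be slower than the thermal loss of the diene (silyl migration, hydrolysis by traces of water, oligomerisation), or the ketene acetal may add to the ring B aldehyde in an uncatalysed Mukaiyama-type aldol. The fallback sets out from 14 and uses a cyclic bis(silyl enol ether), which is less nucleophilic towards aldehydes and tolerates higher temperatures, in an Alder–Rickert sequence (Diels–Alder then retro-Diels–Alder). Commercial 2,5,5-trimethylcyclohexane-1,3-dione (CC1C(=O)CC(C)(C)CC1=O) would be silylated twice with TMSOTf and Et3N in Et2O (0 °C → rt), first to 2,5,5-trimethyl-3-(trimethylsilyloxy)cyclohex-2-en-1-one F1, not isolated, and then to 2,5,5-trimethyl-1,3-bis(trimethylsilyloxy)cyclohexa-1,3-diene F2. Heating 14 with F2 in o-xylene at 140–150 °C should give methyl 3-({[3-formyl-2,4-bis(methoxymethoxy)-6-methylbenzoyl]oxy}methyl)-6,8,8-trimethyl-1,5-bis(trimethylsilyloxy)bicyclo[2.2.2]octa-2,5-diene-2-carboxylate F3, not isolated, with the CH terminus of the diene on the ynoate β-carbon as in step 9. F3 loses 2-methylpropene by retro-Diels–Alder reaction and thereby comes back to the route at 20, which the citric acid work-up of step 9 turns into 21.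

Step 4. Addition of the lithium amide to the hindered, di-ortho-substituted aldehyde may be incomplete, leaving free carbonyl for n-BuLi to attack, and the aryllithium may be protonated or butylated before CO2 arrives. The fallback sets out from 6 and takes the formyl carbon through the lithiation at the alcohol oxidation level. NaBH4 in MeOH–THF at 0 °C should give [3-bromo-2,6-bis(methoxymethoxy)-4-methylphenyl]methanol F4. n-BuLi (2.2 equiv) in THF at −78 °C would form lithium [3-lithio-2,6-bis(methoxymethoxy)-4-methylphenyl]methanolate F5, not isolated, which CO2 and a cold work-up at pH 3 convert into 3-(hydroxymethyl)-2,4-bis(methoxymethoxy)-6-methylbenzoic acid F6. The carboxyl and hydroxymethyl groups are meta, so no lactone can form. Dess–Martin oxidation of the benzylic alcohol (NaHCO3, CH2Cl2, rt) comes back to the route at 10.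

Step 6. Base-induced propargyl–allenyl isomerisation or oligomerisation of the bromo ynoate, or conjugate addition to it, may outrun the O-alkylation. The fallback sets out from 10 and 11 and activates the alcohol instead of using a halide. Mitsunobu esterification (PPh3 and DIAD pre-mixed in toluene at −20 °C so that no free phosphine meets the ynoate, then 10 and 11, → rt) should give 14 directly, where it comes back to the route. The carboxylate again attacks an unhindered CH2, and step 5 is no longer needed. No new compound is made (F0).

**Further compounds**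
F1 | step 9 | 2,5,5-trimethyl-3-(trimethylsilyloxy)cyclohex-2-en-1-one | CC1=C(O[Si](C)(C)C)CC(C)(C)CC1=O
F2 | step 9 | 2,5,5-trimethyl-1,3-bis(trimethylsilyloxy)cyclohexa-1,3-diene | CC1=C(O[Si](C)(C)C)CC(C)(C)C=C1O[Si](C)(C)C
F3 | step 9 | methyl 3-({[3-formyl-2,4-bis(methoxymethoxy)-6-methylbenzoyl]oxy}methyl)-6,8,8-trimethyl-1,5-bis(trimethylsilyloxy)bicyclo[2.2.2]octa-2,5-diene-2-carboxylate, racemic | COC(=O)C1=C(COC(=O)c2c(C)cc(OCOC)c(C=O)c2OCOC)C2C(O[Si](C)(C)C)=C(C)C1(O[Si](C)(C)C)CC2(C)C
F4 | step 4 | [3-bromo-2,6-bis(methoxymethoxy)-4-methylphenyl]methanol | OCc1c(OCOC)c(Br)c(C)cc1OCOC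
F5 | step 4 | lithium [3-lithio-2,6-bis(methoxymethoxy)-4-methylphenyl]methanolate | [Li]OCc1c(OCOC)c([Li])c(C)cc1OCOC
F6 | step 4 | 3-(hydroxymethyl)-2,4-bis(methoxymethoxy)-6-methylbenzoic acid | OCc1c(OCOC)c(C(=O)O)c(C)cc1OCOC
F0 | step 6 | none | none
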